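**Strategy.** Everything rests on cutting the bond between the enol-ether oxygen and the central catechol ring. In that ring the enol-ether oxygen sits para to the cinnamate carbon and a free hydroxyl sits on the neighbouring carbon, so the methyl ester carbonyl can be tied to that hydroxyl oxygen as a six-membered aryl lactone. The ester tether then delivers the pyruvate enolate oxygen to a ring carbon bearing fluorine para to a formyl group: one intramolecular SNAr forms the O–aryl bond, closes the 1,4-benzodioxin-2-one ring and decides which catechol oxygen is etherified. The precursor is the 2-fluoro-5-formylphenyl ester of the arylpyruvic acid, stored as its Z silyl enol ether and unmasked by fluoride.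

Key step: step 6

Assumption: the arylpyruvic acid of step 3 is drawn as its keto tautomer although it is handled largely as the Z enol, and commercial danshensu sodium salt is taken to be the (R)-enantiomer.

**Route**

Step 1
Reactants: 1 3,4-dihydroxybenzaldehyde
Product: 2 3,4-bis(allyloxy)benzaldehyde
Conditions: allyl bromide, K2CO3, DMF, 60 °C
Reagents that add atoms: allyl bromide, C=CCBr
Why: Williamson etherification of both phenoxides by allyl bromide, with the aldehyde inert to K2CO3 in DMF.

Step 2
Reactants: 2 3,4-bis(allyloxy)benzaldehyde; 3 hydantoin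
Product: 4 (5Z)-5-[3,4-bis(allyloxy)benzylidene]imidazolidine-2,4-dione
Conditions: ethanolamine, EtOH/H2O, reflux
Reagents that add atoms: none
Why: Knoevenagel condensation at the acidic C5 methylene of hydantoin should give the conjugated arylidene as the thermodynamic Z isomer, whose geometry is of no consequence because it is erased in the next step.

Step 3
Reactants: 4 (5Z)-5-[3,4-bis(allyloxy)benzylidene]imidazolidine-2,4-dione
Product: 5 3-[3,4-bis(allyloxy)phenyl]-2-oxopropanoic acid
Conditions: 20% aq. NaOH, reflux, N2; then HCl, 0 °C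
Reagents that add atoms: water, O
Why: Alkaline hydrolysis opens the hydantoin to a ureidoacrylate whose enamine is hydrolysed to the α-keto acid (the classical hydantoin route to arylpyruvic acids), allyl aryl ethers being stable to aqueous NaOH and exclusion of air preventing oxidative cleavage of the keto acid.

Step 4
Reactants: 5 3-[3,4-bis(allyloxy)phenyl]-2-oxopropanoic acid
Product: 7 (Z)-3-[3,4-bis(allyloxy)phenyl]-2-[(tert-butyldimethylsilyl)oxy]acrylic acid, via bis-silyl derivative 6 (not isolated)
Conditions: TBSCl, imidazole, DMF, 0 °C to rt; then AcOH, THF/H2O, rt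
Reagents that add atoms: tert-butyldimethylsilyl chloride, CC(C)(C)[Si](C)(C)Cl
Why: O-Silylation of the carboxyl and enol oxygens followed by selective solvolysis of the far more labile silyl ester should give the acid with the enol locked as its Z silyl ether (the geometry of the stable enol), so that the enol oxygen cannot be acylated and the keto form cannot undergo aldol reactions in the coupling that follows.

Step 5
Reactants: 7 (Z)-3-[3,4-bis(allyloxy)phenyl]-2-[(tert-butyldimethylsilyl)oxy]acrylic acid; 8 4-fluoro-3-hydroxybenzaldehyde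
Product: 9 2-fluoro-5-formylphenyl (Z)-3-[3,4-bis(allyloxy)phenyl]-2-[(tert-butyldimethylsilyl)oxy]acrylate
Conditions: EDC·HCl, DMAP (cat.), CH2Cl2, 0 °C to rt
Reagents that add atoms: none
Why: Steglich esterification, in which the carbodiimide-activated acid is passed by DMAP to the acidic phenol while the silyl enol ether, the aldehyde and the aryl fluoride are inert to the neutral conditions.

Step 6
Reactants: 9 2-fluoro-5-formylphenyl (Z)-3-[3,4-bis(allyloxy)phenyl]-2-[(tert-butyldimethylsilyl)oxy]acrylate
Product: 11 (3Z)-3-[3,4-bis(allyloxy)benzylidene]-2-oxo-2,3-dihydro-1,4-benzodioxine-7-carbaldehyde, via cesium enolate 10 (not isolated)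
Conditions: CsF (1.2 equiv), 4 Å MS, DMF (0.01 M), slow addition of 9, 50–80 °C
Reagents that add atoms: none
Why: Proposed new method: fluoride removes the silyl group to give the free cesium Z-enolate 10, whose oxygen adds to the C–F carbon para to the formyl group, and loss of fluoride from the Meisenheimer complex gives the aryl lactone and returns the fluoride; the closest known reaction types are intramolecular SNAr O-arylations by enolates and phenoxides on para-acyl fluoroarenes (benzofuran, chromone and benzodioxine closures) and fluoride-triggered SNAr of aryl silyl ethers on activated aryl fluorides. The 1,4-benzodioxin-2-one ring closes by a 6-(enolexo)-exo-trig addition followed by elimination. No stereocenter is formed, and the Z geometry of the silyl enol ether should be carried into the arylidene lactone because the aprotic medium offers no path through the keto form. The step needs O- over C-arylation, and ring size cannot supply it, since attack through the benzylic carbon would also close a six-membered ring and end as a 4-aryl-3-hydroxycoumarin. What should secure it is orbital alignment in the substrate: with the aryl ring twisted out of the planar ester–enolate unit, as in any aryl ester, the in-plane lone pair of the enolate oxygen points at the C–F carbon, whereas the benzylic carbon could reach it only with a π lobe perpendicular to that plane, and a non-chelated cesium enolate in DMF keeps its oxygen, not its carbon, on the side of the ester oxygen. Slow addition at high dilution should hold down intermolecular aldol addition to the formyl group and acyl transfer.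

Step 7
Reactants: 11 (3Z)-3-[3,4-bis(allyloxy)benzylidene]-2-oxo-2,3-dihydro-1,4-benzodioxine-7-carbaldehyde
Product: 13 methyl (Z)-2-[2-(allyloxy)-4-formylphenoxy]-3-[3,4-bis(allyloxy)phenyl]acrylate, via phenol methyl ester 12 (not isolated)
Conditions: NaOMe (1.05 equiv), MeOH/THF, 0 °C; then allyl bromide, DMF, rt
Reagents that add atoms: sodium methoxide, C[O-].[Na+]; allyl bromide, C=CCBr
Why: Transesterification by methoxide opens the activated aryl lactone to the methyl ester and a phenoxide, which is capped in the same flask by Williamson allylation so that it can neither re-lactonise nor be acylated in the amine-mediated condensation, the Z enol ether being untouched.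

Step 8
Reactants: 14 sodium (R)-3-(3,4-dihydroxyphenyl)-2-hydroxypropanoate (danshensu sodium salt)
Product: 15 allyl (R)-3-[3,4-bis(allyloxy)phenyl]-2-hydroxypropanoate
Conditions: allyl bromide, K2CO3, DMF, rt
Reagents that add atoms: allyl bromide, C=CCBr
Why: Williamson-type alkylation of the carboxylate and both phenoxides, in which the secondary alcohol is not deprotonated by K2CO3 and the stereocenter, taken from the chiral pool, is not involved.

Step 9
Reactants: 15 allyl (R)-3-[3,4-bis(allyloxy)phenyl]-2-hydroxypropanoate; 16 Meldrum's acid (2,2-dimethyl-1,3-dioxane-4,6-dione)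
Product: 17 3-{[(2R)-1-(allyloxy)-3-[3,4-bis(allyloxy)phenyl]-1-oxopropan-2-yl]oxy}-3-oxopropanoic acid
Conditions: toluene, 100 °C
Reagents that add atoms: none
Why: Alcoholysis of Meldrum's acid by the secondary alcohol, with loss of acetone, should give the malonic half ester with retention, since the carbinol C–O bond is not broken.

Step 10
Reactants: 13 methyl (Z)-2-[2-(allyloxy)-4-formylphenoxy]-3-[3,4-bis(allyloxy)phenyl]acrylate; 17 3-{[(2R)-1-(allyloxy)-3-[3,4-bis(allyloxy)phenyl]-1-oxopropan-2-yl]oxy}-3-oxopropanoic acid
Product: 18 allyl (2R)-2-{[(2E)-3-{3-(allyloxy)-4-[(1Z)-2-[3,4-bis(allyloxy)phenyl]-1-(methoxycarbonyl)ethenyl]oxyphenyl}prop-2-enoyl]oxy}-3-[3,4-bis(allyloxy)phenyl]propanoate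
Conditions: pyridine, piperidine (cat.), 70 °C
Reagents that add atoms: none
Why: Knoevenagel–Doebner condensation of the aldehyde with the malonic half ester, with decarboxylation, should give the E cinnamate under conditions mild enough to leave the α-acyloxy ester stereocenter and the Z enol ether unchanged.

Step 11
Reactants: 18 allyl (2R)-2-{[(2E)-3-{3-(allyloxy)-4-[(1Z)-2-[3,4-bis(allyloxy)phenyl]-1-(methoxycarbonyl)ethenyl]oxyphenyl}prop-2-enoyl]oxy}-3-[3,4-bis(allyloxy)phenyl]propanoate
Product: 19 (2R)-2-{[(2E)-3-{4-[(1Z)-2-(3,4-dihydroxyphenyl)-1-(methoxycarbonyl)ethenyl]oxy-3-hydroxyphenyl}prop-2-enoyl]oxy}-3-(3,4-dihydroxyphenyl)propanoic acid (CNP0242322.1)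
Conditions: Pd(PPh3)4 (cat.), morpholine, THF, rt, argon; then aq. citric acid
Reagents that add atoms: none
Why: Tsuji–Trost deallylation, in which zerovalent palladium ionises the five allyl aryl ethers and the allyl ester to π-allyl complexes that morpholine traps, should free all phenols and the acid without touching the methyl ester, the enol ether, the cinnamate or the stereocenter.

**Compound list**

1 | 3,4-dihydroxybenzaldehyde | O=Cc1ccc(O)c(O)c1 | starting material
2 | 3,4-bis(allyloxy)benzaldehyde | O=Cc1ccc(OCC=C)c(OCC=C)c1 | intermediate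
3 | hydantoin (imidazolidine-2,4-dione) | O=C1CNC(=O)N1 | starting material
4 | (5Z)-5-[3,4-bis(allyloxy)benzylidene]imidazolidine-2,4-dione | O=C1NC(=O)/C(=C/c2ccc(OCC=C)c(OCC=C)c2)N1 | intermediate
5 | 3-[3,4-bis(allyloxy)phenyl]-2-oxopropanoic acid (keto tautomer drawn) | O=C(O)C(=O)Cc1ccc(OCC=C)c(OCC=C)c1 | intermediate
6 | tert-butyldimethylsilyl (Z)-3-[3,4-bis(allyloxy)phenyl]-2-[(tert-butyldimethylsilyl)oxy]acrylate | CC(C)(C)[Si](C)(C)OC(=O)/C(O[Si](C)(C)C(C)(C)C)=C/c1ccc(OCC=C)c(OCC=C)c1 | intermediate (not isolated)
7 | (Z)-3-[3,4-bis(allyloxy)phenyl]-2-[(tert-butyldimethylsilyl)oxy]acrylic acid | OC(=O)/C(O[Si](C)(C)C(C)(C)C)=C/c1ccc(OCC=C)c(OCC=C)c1 | intermediate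
8 | 4-fluoro-3-hydroxybenzaldehyde | O=Cc1ccc(F)c(O)c1 | starting material
9 | 2-fluoro-5-formylphenyl (Z)-3-[3,4-bis(allyloxy)phenyl]-2-[(tert-butyldimethylsilyl)oxy]acrylate | O=Cc1ccc(F)c(OC(=O)/C(O[Si](C)(C)C(C)(C)C)=C/c2ccc(OCC=C)c(OCC=C)c2)c1 | intermediate (key-step precursor)
10 | cesium (Z)-enolate of 2-fluoro-5-formylphenyl 3-[3,4-bis(allyloxy)phenyl]-2-oxopropanoate | O=Cc1ccc(F)c(OC(=O)/C([O-])=C/c2ccc(OCC=C)c(OCC=C)c2)c1.[Cs+] | intermediate (not isolated)
11 | (3Z)-3-[3,4-bis(allyloxy)benzylidene]-2-oxo-2,3-dihydro-1,4-benzodioxine-7-carbaldehyde | O=Cc1ccc2c(c1)OC(=O)/C(=C/c1ccc(OCC=C)c(OCC=C)c1)O2 | intermediate (key-step product)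
12 | methyl (Z)-3-[3,4-bis(allyloxy)phenyl]-2-(4-formyl-2-hydroxyphenoxy)acrylate (present as its sodium phenoxide) | COC(=O)/C(=C/c1ccc(OCC=C)c(OCC=C)c1)Oc1ccc(C=O)cc1O | intermediate (not isolated)
13 | methyl (Z)-2-[2-(allyloxy)-4-formylphenoxy]-3-[3,4-bis(allyloxy)phenyl]acrylate | COC(=O)/C(=C/c1ccc(OCC=C)c(OCC=C)c1)Oc1ccc(C=O)cc1OCC=C | intermediate
14 | sodium (R)-3-(3,4-dihydroxyphenyl)-2-hydroxypropanoate (danshensu sodium salt) | O[C@H](Cc1ccc(O)c(O)c1)C(=O)[O-].[Na+] | starting material
15 | allyl (R)-3-[3,4-bis(allyloxy)phenyl]-2-hydroxypropanoate | O[C@H](Cc1ccc(OCC=C)c(OCC=C)c1)C(=O)OCC=C | intermediate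
16 | Meldrum's acid (2,2-dimethyl-1,3-dioxane-4,6-dione) | CC1(C)OC(=O)CC(=O)O1 | starting material
17 | 3-{[(2R)-1-(allyloxy)-3-[3,4-bis(allyloxy)phenyl]-1-oxopropan-2-yl]oxy}-3-oxopropanoic acid | OC(=O)CC(=O)O[C@H](Cc1ccc(OCC=C)c(OCC=C)c1)C(=O)OCC=C | intermediate
18 | allyl (2R)-2-{[(2E)-3-{3-(allyloxy)-4-[(1Z)-2-[3,4-bis(allyloxy)phenyl]-1-(methoxycarbonyl)ethenyl]oxyphenyl}prop-2-enoyl]oxy}-3-[3,4-bis(allyloxy)phenyl]propanoate | COC(=O)/C(=C/c1ccc(OCC=C)c(OCC=C)c1)Oc1ccc(/C=C/C(=O)O[C@H](Cc2ccc(OCC=C)c(OCC=C)c2)C(=O)OCC=C)cc1OCC=C | intermediate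
19 | (2R)-2-{[(2E)-3-{4-[(1Z)-2-(3,4-dihydroxyphenyl)-1-(methoxycarbonyl)ethenyl]oxy-3-hydroxyphenyl}prop-2-enoyl]oxy}-3-(3,4-dihydroxyphenyl)propanoic acid | COC(=O)/C(=C/c1ccc(O)c(O)c1)Oc1ccc(/C=C/C(=O)O[C@H](Cc2ccc(O)c(O)c2)C(=O)O)cc1O | target

**Step count.** Total: 11 steps. Longest linear sequence: 9 steps (steps 1 to 7, 10 and 11); steps 8 and 9 form the side branch.

**Steps most likely to fail**

Step 6 (Proposed new method). Arylation through the benzylic carbon, cleavage of the activated aryl ester tether, or intermolecular aldol addition and acyl transfer may outrun the O-arylation. The ester conformer needed for lactone closure may also be too sparsely populated for ring closure at a temperature the tether survives. The fallback uses known chemistry and builds the enol ether from the other side, the vinyl carbon–oxygen bond by O–H insertion and the alkene by olefination. It sets out from 1. Alkylation of the dianion of 1 (NaH, 2.2 equiv, DMSO, then one equivalent of allyl bromide) should take place at the more nucleophilic 3-oxide and give 3-(allyloxy)-4-hydroxybenzaldehyde F1. Knoevenagel–Doebner condensation of this aldehyde with 17 (pyridine, piperidine) should give the phenolic cinnamate allyl (2R)-2-{[(2E)-3-[3-(allyloxy)-4-hydroxyphenyl]prop-2-enoyl]oxy}-3-[3,4-bis(allyloxy)phenyl]propanoate F2. Rh2(OAc)4-catalysed O–H insertion of methyl 2-diazo-2-(dimethoxyphosphoryl)acetate into its phenol (toluene, 80 °C) should give the aryloxyphosphonoacetate methyl 2-(dimethoxyphosphoryl)-2-(aryloxy)acetate F3, a mixture of epimers at the phosphonate carbon. Horner–Wadsworth–Emmons olefination of this phosphonate with 2 (LiCl, DBU, MeCN) should give mainly the Z enol ether and, after removal of the E isomer, comes back to the route at 18.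

Step 4. The enol silyl group may be lost while the silyl ester is unmasked, leaving a free enol that acylates itself in the coupling. The fallback avoids the free acid altogether. It sets out from 5, which is bis-silylated as in step 4 but worked up without water so that 6 is kept. Oxalyl chloride with catalytic DMF in CH2Cl2 should convert the silyl ester directly into (Z)-3-[3,4-bis(allyloxy)phenyl]-2-[(tert-butyldimethylsilyl)oxy]acryloyl chloride F4. This acid chloride acylates 8 (pyridine, CH2Cl2, 0 °C) and the route is rejoined at 9.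

Step 10. Condensation of the electron-rich aldehyde may be slow enough for amine attack on the acrylate and ester groups, or for epimerisation next to the allyl ester, to compete at the temperature needed for decarboxylation. The fallback replaces the decarboxylative condensation by a phosphonate olefination at room temperature. It sets out from 15. Steglich esterification of 15 with 2-(diethoxyphosphoryl)acetic acid (EDC·HCl, DMAP, CH2Cl2) should give allyl (2R)-3-[3,4-bis(allyloxy)phenyl]-2-{[2-(diethoxyphosphoryl)acetyl]oxy}propanoate F5. Masamune–Roush Horner–Wadsworth–Emmons olefination of 13 with this phosphonate (LiCl, iPr2NEt, MeCN, rt) should give the E cinnamate and comes back to the route at 18.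

**Further compounds**

F1 | step 6 | 3-(allyloxy)-4-hydroxybenzaldehyde | O=Cc1ccc(O)c(OCC=C)c1
F2 | step 6 | allyl (2R)-2-{[(2E)-3-[3-(allyloxy)-4-hydroxyphenyl]prop-2-enoyl]oxy}-3-[3,4-bis(allyloxy)phenyl]propanoate | Oc1ccc(/C=C/C(=O)O[C@H](Cc2ccc(OCC=C)c(OCC=C)c2)C(=O)OCC=C)cc1OCC=C
F3 | step 6 | allyl (2R)-2-{[(2E)-3-{3-(allyloxy)-4-[1-(dimethoxyphosphoryl)-2-methoxy-2-oxoethoxy]phenyl}prop-2-enoyl]oxy}-3-[3,4-bis(allyloxy)phenyl]propanoate (epimers at the phosphonate carbon) | COC(=O)C(Oc1ccc(/C=C/C(=O)O[C@H](Cc2ccc(OCC=C)c(OCC=C)c2)C(=O)OCC=C)cc1OCC=C)P(=O)(OC)OC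
F4 | step 4 | (Z)-3-[3,4-bis(allyloxy)phenyl]-2-[(tert-butyldimethylsilyl)oxy]acryloyl chloride | O=C(Cl)/C(O[Si](C)(C)C(C)(C)C)=C/c1ccc(OCC=C)c(OCC=C)c1
F5 | step 10 | allyl (2R)-3-[3,4-bis(allyloxy)phenyl]-2-{[2-(diethoxyphosphoryl)acetyl]oxy}propanoate | CCOP(=O)(CC(=O)O[C@H](Cc1ccc(OCC=C)c(OCC=C)c1)C(=O)OCC=C)OCC
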